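The route rests on two bonds at the former alkene of a cyclohexene: C4–C5, which closes the cyclopentane, and O11–C6, which closes the lactone (core locants are defined below). The feature exploited is the quaternary ring-fusion carbon C1: it holds the cyclopentane methylene C2 and the lactone carbonyl C10 on opposite faces of the six-membered carbocycle, so an aldehyde on the C2 arm and a tert-butyl ester at C10 can add anti across C5=C6. One Lewis-acid operation therefore builds two rings, two skeletal bonds and three stereocentres. Its precursor is a single-enantiomer β,γ-unsaturated cyclohexanone carrying the tert-butyl ester and a 3-oxopropyl chain on one quaternary carbon.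

Key step: step 5

Remark (locants): the core is numbered as 11-oxatricyclo[4.3.2.0^1,5]undecane: C1 quaternary ring-fusion carbon; C2, C3 cyclopentane CH2; C4 linker-bearing carbon; C5 ring-fusion CH; C6 methyl-bearing carbon; C7, C8 CH2; C9 bromine-bearing carbon; C10 lactone carbonyl; O11 lactone oxygen.
Assumption: the cupreidine-derived catalyst of step 4 is taken to give the S adduct; should the sense be the reverse, its cupreine-derived pseudoenantiomer is used.
Assumption: the side-ring bromoketone is made racemic and resolved; the R enantiomer is to be assigned by anomalous-dispersion X-ray analysis of a crystalline derivative.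

Step 1
Reactants: 1 4-methylanisole
Product: 2 1-methoxy-4-methylcyclohexa-1,4-diene
Conditions: Li, NH3(l), THF, t-BuOH, −78 to −33 °C; then NH4Cl
Reagents that add atoms: none
Why: Birch reduction, in which the two donor-substituted carbons stay sp2, so the 1,4-diene carries OMe and Me on its double bonds; no stereocentre forms.

Step 2
Reactants: 2 1-methoxy-4-methylcyclohexa-1,4-diene
Product: 3 4-methylcyclohex-3-en-1-one
Conditions: (CO2H)2 (cat.), MeOH–H2O, rt
Reagents that add atoms: water, O
Why: Mild acid hydrolysis of the enol ether; oxalic acid is weak enough to leave the trisubstituted alkene out of conjugation.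

Step 3
Reactants: 3 4-methylcyclohex-3-en-1-one; 4 di-tert-butyl dicarbonate
Product: 6 racemic tert-butyl 3-methyl-6-oxocyclohex-2-ene-1-carboxylate, via lithium dienolate 5 (not isolated)
Conditions: LiHMDS (2.1 equiv), THF, −78 °C; Boc2O, −78 to 0 °C; aq. NH4Cl
Reagents that add atoms: di-tert-butyl dicarbonate (4), CC(C)(C)OC(=O)OC(=O)OC(C)(C)C
Why: Claisen-type C-acylation of a ketone enolate: the CH2 between C=O and C=C is deprotonated, the extended lithium enolate is acylated at its α-carbon, and the second equivalent of base stores the acidic product as its enolate; the new CH centre is racemic and is set in step 4.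

Step 4
Reactants: 6 racemic tert-butyl 3-methyl-6-oxocyclohex-2-ene-1-carboxylate; 7 acrolein
Product: 8 tert-butyl (1S)-3-methyl-6-oxo-1-(3-oxopropyl)cyclohex-2-ene-1-carboxylate
Conditions: 9-O-(9-phenanthryl)cupreidine (10 mol %), CH2Cl2, −25 °C
Reagents that add atoms: acrolein (7), C=CC=O
Why: Cinchona-catalysed enantioselective Michael addition: the quinuclidine base forms the enolate ion pair of the tert-butyl β-keto ester while the 6′-OH binds acrolein, so the enal meets one face of the α-carbon and the quaternary centre is set under catalyst control.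

Step 5
Reactants: 8 tert-butyl (1S)-3-methyl-6-oxo-1-(3-oxopropyl)cyclohex-2-ene-1-carboxylate
Product: 10 (1S,4R,5R,6S)-4-hydroxy-6-methyl-11-oxatricyclo[4.3.2.0^1,5]undecane-9,10-dione, via C6 tertiary carbocation 9 (not isolated)
Conditions: Me2AlCl (2.5 equiv), CH2Cl2, −78 to −20 °C; 1 M HCl
Reagents that add atoms: none
Why: Me2AlCl binds the aldehyde and the C5=C6 alkene attacks it through its CH carbon (C5), which closes the cyclopentane and leaves tertiary carbocation 9 at methyl-bearing C6; the tert-butyl ester carbonyl oxygen then traps C6 and isobutene is lost, giving the γ-lactone. The closest known reaction types are the alkylaluminium-halide Prins/carbonyl-ene cyclisation of alkenyl aldehydes and the lactonisation of tert-butyl esters by capture of a tertiary cation. The cyclopentane closes 5-exo-trig at the carbonyl with the alkene exocyclic to the new ring, and the lactone closes by 5-exo capture of the cation that lies 1,3 to the ester carbon. C5 is fixed by the three-carbon tether, which reaches the alkene only on the face of C1 that carries it (cis ring fusion), C6 is fixed by the ester on the opposite face (anti addition), and C4 should form mainly with the aluminium-bound oxygen turned away from C6, a centre that is erased in step 6. The step needs activation of the aldehyde in preference to the ketone, attack through C5 and not C6, and trapping faster than proton loss: the more basic and unhindered aldehyde, the Markovnikov bias of the trisubstituted alkene with the five-membered transition state, and the ester held 1,3 to the cation secure these, while the Al–Me bonds scavenge protons so that the alkene is not lactonised before the Prins step.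

Step 6
Reactants: 10 (1S,4R,5R,6S)-4-hydroxy-6-methyl-11-oxatricyclo[4.3.2.0^1,5]undecane-9,10-dione
Product: 11 (1S,5S,6S)-6-methyl-11-oxatricyclo[4.3.2.0^1,5]undecane-4,9,10-trione
Conditions: Dess–Martin periodinane, NaHCO3, CH2Cl2, 0 °C to rt
Reagents that add atoms: none
Why: Dess–Martin oxidation of the secondary alcohol under buffered conditions; the C4 carbinol centre is removed, so its epimer composition does not matter.

Step 7
Reactants: 11 (1S,5S,6S)-6-methyl-11-oxatricyclo[4.3.2.0^1,5]undecane-4,9,10-trione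
Product: 12 (1S,5S,6S)-6-methyl-4-methylidene-11-oxatricyclo[4.3.2.0^1,5]undecane-9,10-dione
Conditions: Ph3PCH3Br, KHMDS, THF, 0 °C; then 11 (1.1 equiv ylide), −78 to 0 °C
Reagents that add atoms: methyltriphenylphosphonium bromide, C[P+](c1ccccc1)(c1ccccc1)c1ccccc1.[Br-]
Why: Wittig methylenation, site-selective for the C4 cyclopentanone because the C9 ketone is neopentylic (next to quaternary C1) and is screened by the lactone bridge on one face and by C4 on the other; no stereocentre changes.

Step 8
Reactants: 12 (1S,5S,6S)-6-methyl-4-methylidene-11-oxatricyclo[4.3.2.0^1,5]undecane-9,10-dione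
Product: 13 (1S,5S,6S,9S)-9-hydroxy-6-methyl-4-methylidene-11-oxatricyclo[4.3.2.0^1,5]undecan-10-one
Conditions: L-Selectride, THF, −78 °C; aq. NH4Cl
Reagents that add atoms: none
Why: Bulky-hydride ketone reduction: the axial trajectory at C9 is closed by C4, which is syn-axial on C5, so hydride arrives along the equatorial direction on the lactone side and gives the axial 9S alcohol.

Step 9
Reactants: 13 (1S,5S,6S,9S)-9-hydroxy-6-methyl-4-methylidene-11-oxatricyclo[4.3.2.0^1,5]undecan-10-one
Product: 14 (1R,5S,6S,9R)-9-bromo-6-methyl-4-methylidene-11-oxatricyclo[4.3.2.0^1,5]undecan-10-one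
Conditions: CBr4, PPh3, pyridine (cat.), toluene, 0 to 60 °C
Reagents that add atoms: carbon tetrabromide, BrC(Br)(Br)Br
Why: Appel reaction: bromide displaces the axial alkoxyphosphonium group from the equatorial side with inversion, giving the equatorial 9R bromide cis to the lactone carbonyl, while the acyl-bearing quaternary neighbour disfavours ionisation and rearrangement.

Step 10
Reactants: 14 (1R,5S,6S,9R)-9-bromo-6-methyl-4-methylidene-11-oxatricyclo[4.3.2.0^1,5]undecan-10-one
Product: 16 (1R,4S,5S,6S,9R)-9-bromo-4-(hydroxymethyl)-6-methyl-11-oxatricyclo[4.3.2.0^1,5]undecan-10-one, via B-alkyl-9-BBN adduct 15 (not isolated)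
Conditions: 9-BBN, THF, 0 °C to rt; then H2O2, pH 7 phosphate buffer, 0 °C to rt
Reagents that add atoms: hydrogen peroxide, OO
Why: Hydroboration–oxidation: boron adds to the terminal carbon and hydrogen to C4 from the convex face of the cis-fused cyclopentane (the face of H-5, away from C6 and C9), which puts the CH2OH group on the concave face as the target requires, and the neutral oxidation spares lactone and bromide.

Step 11
Reactants: 16 (1R,4S,5S,6S,9R)-9-bromo-4-(hydroxymethyl)-6-methyl-11-oxatricyclo[4.3.2.0^1,5]undecan-10-one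
Product: 17 (1R,4S,5S,6S,9R)-9-bromo-4-(iodomethyl)-6-methyl-11-oxatricyclo[4.3.2.0^1,5]undecan-10-one
Conditions: I2, PPh3, imidazole, CH2Cl2, 0 °C to rt
Reagents that add atoms: iodine, II
Why: Appel-type iodination of the primary alcohol by SN2 at the CH2 carbon; no stereocentre is touched and the secondary bromide is inert.

Step 12
Reactants: 18 6-methylhept-5-en-2-one
Product: 20 6-methylhepta-1,5-dien-2-yl acetate, via lithium enolate 19 (not isolated)
Conditions: LDA, THF, −78 °C; Ac2O, −78 to 0 °C
Reagents that add atoms: acetic anhydride, CC(=O)OC(C)=O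
Why: Kinetic enolate formation at the methyl group followed by O-acetylation gives the terminal enol acetate; no stereocentre forms.

Step 13
Reactants: 20 6-methylhepta-1,5-dien-2-yl acetate
Product: 21 racemic 4-bromo-3,3-dimethylcyclohexan-1-one
Conditions: Et2SBr·SbCl5Br (BDSB), MeNO2, −25 °C; aq. NaHCO3/Na2SO3
Reagents that add atoms: bromodiethylsulfonium bromopentachloroantimonate, CC[S+](Br)CC.Br[Sb-](Cl)(Cl)(Cl)(Cl)Cl
Why: Bromonium-induced cation–olefin cyclisation of a 1,5-diene: Br+ is taken by the electron-richer trisubstituted alkene (an enol acetate is chosen because it is no richer than a 1,1-dialkyl alkene, whereas a silyl enol ether would be brominated directly), the enol acetate CH2 attacks the tertiary carbon through a chair, and the acyloxy cation loses its acetyl group to give the ketone with its single stereocentre racemic.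

Step 14
Reactants: 21 racemic 4-bromo-3,3-dimethylcyclohexan-1-one
Product: 22 (4R)-4-bromo-3,3-dimethylcyclohexan-1-one
Conditions: preparative SFC, amylose tris(3,5-dimethylphenylcarbamate) phase, CO2/i-PrOH
Reagents that add atoms: none
Why: Resolution of the racemate by chromatography on a chiral stationary phase; no bond is made or broken, and the neutral medium avoids the base-induced loss of bromide to which a γ-bromo ketone is prone.

Step 15
Reactants: 17 (1R,4S,5S,6S,9R)-9-bromo-4-(iodomethyl)-6-methyl-11-oxatricyclo[4.3.2.0^1,5]undecan-10-one; 22 (4R)-4-bromo-3,3-dimethylcyclohexan-1-one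
Product: 24 (1R,4R,5S,6S,9R)-9-bromo-4-{[(1R,4R)-4-bromo-1-hydroxy-3,3-dimethylcyclohexyl]methyl}-6-methyl-11-oxatricyclo[4.3.2.0^1,5]undecan-10-one, via alkylsamarium diiodide 23 (not isolated)
Conditions: SmI2 (2.5 equiv), NiI2 (1 mol %), THF, 0 °C; slow addition of 17 + 22 (1.5 equiv); aq. NH4Cl
Reagents that add atoms: (4R)-4-bromo-3,3-dimethylcyclohexan-1-one (22), O=C1CC[C@@H](Br)C(C)(C)C1
Why: Samarium Barbier reaction: SmI2 reduces the primary C–I bond in preference to the two hindered secondary C–Br bonds (no HMPA), and the organosamarium, trapped by the ketone as it forms, adds along the equatorial direction anti to the axial 3-methyl group of the bromine-equatorial chair, which should give the 1R carbinol with O cis to Br.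

Step 16
Reactants: 24 (1R,4R,5S,6S,9R)-9-bromo-4-{[(1R,4R)-4-bromo-1-hydroxy-3,3-dimethylcyclohexyl]methyl}-6-methyl-11-oxatricyclo[4.3.2.0^1,5]undecan-10-one
Product: 25 (1R,4R)-4-bromo-1-{[(1R,4R,5S,6S,9R)-9-bromo-6-methyl-10-oxo-11-oxatricyclo[4.3.2.0^1,5]undecan-4-yl]methyl}-3,3-dimethylcyclohexyl acetate
Conditions: Ac2O, DMAP, Et3N, CH2Cl2, rt to 40 °C
Reagents that add atoms: acetic anhydride, CC(=O)OC(C)=O
Why: DMAP-catalysed acylation of the tertiary alcohol through the N-acetylpyridinium ion; no stereocentre is affected.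

Compound list

1 | 4-methylanisole | COc1ccc(C)cc1 | starting material
2 | 1-methoxy-4-methylcyclohexa-1,4-diene | COC1=CCC(C)=CC1 | intermediate
3 | 4-methylcyclohex-3-en-1-one | CC1=CCC(=O)CC1 | intermediate
4 | di-tert-butyl dicarbonate | CC(C)(C)OC(=O)OC(=O)OC(C)(C)C | starting material
5 | lithium 4-methylcyclohexa-1,3-dien-1-olate | [Li+].[O-]C1=CC=C(C)CC1 | intermediate (not isolated)
6 | racemic tert-butyl 3-methyl-6-oxocyclohex-2-ene-1-carboxylate | CC1=CC(C(=O)OC(C)(C)C)C(=O)CC1 | intermediate
7 | acrolein | C=CC=O | starting material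
8 | tert-butyl (1S)-3-methyl-6-oxo-1-(3-oxopropyl)cyclohex-2-ene-1-carboxylate | O=CCC[C@]1(C(=O)OC(C)(C)C)C=C(C)CCC1=O | intermediate (key-step precursor)
9 | C6 tertiary carbocation of the cis-fused cyclopentanol, tert-butyl ester intact (aluminium on the C4 oxygen not drawn) | O[C@@H]1CC[C@@]2(C(=O)OC(C)(C)C)C(=O)CC[C+](C)[C@@H]12 | intermediate (not isolated)
10 | (1S,4R,5R,6S)-4-hydroxy-6-methyl-11-oxatricyclo[4.3.2.0^1,5]undecane-9,10-dione | O[C@@H]1CC[C@@]23C(=O)O[C@@](C)(CCC2=O)[C@@H]13 | intermediate (key-step product)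
11 | (1S,5S,6S)-6-methyl-11-oxatricyclo[4.3.2.0^1,5]undecane-4,9,10-trione | O=C1CC[C@@]23C(=O)O[C@@](C)(CCC2=O)[C@@H]13 | intermediate
12 | (1S,5S,6S)-6-methyl-4-methylidene-11-oxatricyclo[4.3.2.0^1,5]undecane-9,10-dione | C=C1CC[C@@]23C(=O)O[C@@](C)(CCC2=O)[C@@H]13 | intermediate
13 | (1S,5S,6S,9S)-9-hydroxy-6-methyl-4-methylidene-11-oxatricyclo[4.3.2.0^1,5]undecan-10-one (axial OH) | C=C1CC[C@@]23C(=O)O[C@@](C)(CC[C@@H]2O)[C@@H]13 | intermediate
14 | (1R,5S,6S,9R)-9-bromo-6-methyl-4-methylidene-11-oxatricyclo[4.3.2.0^1,5]undecan-10-one (equatorial Br) | C=C1CC[C@@]23C(=O)O[C@@](C)(CC[C@H]2Br)[C@@H]13 | intermediate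
15 | 9-{[(1R,4S,5S,6S,9R)-9-bromo-6-methyl-10-oxo-11-oxatricyclo[4.3.2.0^1,5]undecan-4-yl]methyl}-9-borabicyclo[3.3.1]nonane | C(B1C2CCCC1CCC2)[C@H]1CC[C@@]23C(=O)O[C@@](C)(CC[C@H]2Br)[C@@H]13 | intermediate (not isolated)
16 | (1R,4S,5S,6S,9R)-9-bromo-4-(hydroxymethyl)-6-methyl-11-oxatricyclo[4.3.2.0^1,5]undecan-10-one | OC[C@H]1CC[C@@]23C(=O)O[C@@](C)(CC[C@H]2Br)[C@@H]13 | intermediate
17 | (1R,4S,5S,6S,9R)-9-bromo-4-(iodomethyl)-6-methyl-11-oxatricyclo[4.3.2.0^1,5]undecan-10-one | IC[C@H]1CC[C@@]23C(=O)O[C@@](C)(CC[C@H]2Br)[C@@H]13 | intermediate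
18 | 6-methylhept-5-en-2-one | CC(=O)CCC=C(C)C | starting material
19 | lithium 6-methylhepta-1,5-dien-2-olate | [Li+].[O-]C(=C)CCC=C(C)C | intermediate (not isolated)
20 | 6-methylhepta-1,5-dien-2-yl acetate | CC(=O)OC(=C)CCC=C(C)C | intermediate
21 | racemic 4-bromo-3,3-dimethylcyclohexan-1-one | O=C1CCC(Br)C(C)(C)C1 | intermediate
22 | (4R)-4-bromo-3,3-dimethylcyclohexan-1-one | O=C1CC[C@@H](Br)C(C)(C)C1 | intermediate
23 | {[(1R,4S,5S,6S,9R)-9-bromo-6-methyl-10-oxo-11-oxatricyclo[4.3.2.0^1,5]undecan-4-yl]methyl}samarium diiodide | I[Sm](I)C[C@H]1CC[C@@]23C(=O)O[C@@](C)(CC[C@H]2Br)[C@@H]13 | intermediate (not isolated)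
24 | (1R,4R,5S,6S,9R)-9-bromo-4-{[(1R,4R)-4-bromo-1-hydroxy-3,3-dimethylcyclohexyl]methyl}-6-methyl-11-oxatricyclo[4.3.2.0^1,5]undecan-10-one | O[C@@]1(C[C@H]2CC[C@@]34C(=O)O[C@@](C)(CC[C@H]3Br)[C@@H]24)CC[C@@H](Br)C(C)(C)C1 | intermediate
25 | (1R,4R)-4-bromo-1-{[(1R,4R,5S,6S,9R)-9-bromo-6-methyl-10-oxo-11-oxatricyclo[4.3.2.0^1,5]undecan-4-yl]methyl}-3,3-dimethylcyclohexyl acetate | CC(=O)O[C@@]1(C[C@H]2CC[C@@]34C(=O)O[C@@](C)(CC[C@H]3Br)[C@@H]24)CC[C@@H](Br)C(C)(C)C1 | target

Total step count: 16. Longest linear sequence: 13 steps (steps 1–11, 15, 16); steps 12–14 form the side-ring branch.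

Steps most likely to fail

Step 5. What may go wrong: after the C–C bond forms, the cationic centre may shed a proton (ene outcome), or the ester oxygen may be held by aluminium, so that the lactone does not close in the same operation.

Step 9. What may go wrong: anti elimination of the axial oxyphosphonium group toward C8, or no substitution at a carbon flanked by quaternary C1. Fallback: setting out from 13, the alcohol is converted (Tf2O, pyridine, CH2Cl2, −30 °C) into (1S,5S,6S,9S)-6-methyl-4-methylidene-10-oxo-11-oxatricyclo[4.3.2.0^1,5]undecan-9-yl trifluoromethanesulfonate F1. This is displaced without delay by Bu4NBr in toluene (−30 °C to rt), a sulfonate displacement by a poorly solvated, non-basic bromide, and comes back to the route at 14.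

Step 15. What may go wrong: electron transfer to the C9–Br bond, or closure of the organosamarium carbon onto C9 (both lie close on the concave face), besides slow addition to the hindered ketone. Fallback: the C9 bromide is installed last. Setting out from 13, TESOTf/2,6-lutidine gives the C9 triethylsilyl ether of 13 F2. 9-BBN and then buffered H2O2 give, by way of the B-alkyl-9-BBN adduct F3, the silyl-protected primary alcohol F4. I2/PPh3/imidazole gives the silyl-protected iodide F5. The samarium Barbier reaction with 22 gives, by way of the alkylsamarium diiodide F6, the silyl-protected tertiary alcohol F7. Ac2O/DMAP gives the silyl-protected acetate F8, and HF·pyridine frees the axial C9 alcohol F9. The Appel conditions of step 9 applied to F9 come back to the route at 25.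

Further compounds

F1 | step 9 | (1S,5S,6S,9S)-6-methyl-4-methylidene-10-oxo-11-oxatricyclo[4.3.2.0^1,5]undecan-9-yl trifluoromethanesulfonate | C=C1CC[C@@]23C(=O)O[C@@](C)(CC[C@@H]2OS(=O)(=O)C(F)(F)F)[C@@H]13
F2 | step 15 | (1S,5S,6S,9S)-6-methyl-4-methylidene-9-(triethylsilyloxy)-11-oxatricyclo[4.3.2.0^1,5]undecan-10-one | C=C1CC[C@@]23C(=O)O[C@@](C)(CC[C@@H]2O[Si](CC)(CC)CC)[C@@H]13
F3 | step 15 | 9-{[(1S,4S,5S,6S,9S)-6-methyl-10-oxo-9-(triethylsilyloxy)-11-oxatricyclo[4.3.2.0^1,5]undecan-4-yl]methyl}-9-borabicyclo[3.3.1]nonane | C(B1C2CCCC1CCC2)[C@H]1CC[C@@]23C(=O)O[C@@](C)(CC[C@@H]2O[Si](CC)(CC)CC)[C@@H]13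
F4 | step 15 | (1S,4S,5S,6S,9S)-4-(hydroxymethyl)-6-methyl-9-(triethylsilyloxy)-11-oxatricyclo[4.3.2.0^1,5]undecan-10-one | OC[C@H]1CC[C@@]23C(=O)O[C@@](C)(CC[C@@H]2O[Si](CC)(CC)CC)[C@@H]13
F5 | step 15 | (1S,4S,5S,6S,9S)-4-(iodomethyl)-6-methyl-9-(triethylsilyloxy)-11-oxatricyclo[4.3.2.0^1,5]undecan-10-one | IC[C@H]1CC[C@@]23C(=O)O[C@@](C)(CC[C@@H]2O[Si](CC)(CC)CC)[C@@H]13
F6 | step 15 | {[(1S,4S,5S,6S,9S)-6-methyl-10-oxo-9-(triethylsilyloxy)-11-oxatricyclo[4.3.2.0^1,5]undecan-4-yl]methyl}samarium diiodide | I[Sm](I)C[C@H]1CC[C@@]23C(=O)O[C@@](C)(CC[C@@H]2O[Si](CC)(CC)CC)[C@@H]13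
F7 | step 15 | (1S,4R,5S,6S,9S)-4-{[(1R,4R)-4-bromo-1-hydroxy-3,3-dimethylcyclohexyl]methyl}-6-methyl-9-(triethylsilyloxy)-11-oxatricyclo[4.3.2.0^1,5]undecan-10-one | O[C@@]1(C[C@H]2CC[C@@]34C(=O)O[C@@](C)(CC[C@@H]3O[Si](CC)(CC)CC)[C@@H]24)CC[C@@H](Br)C(C)(C)C1
F8 | step 15 | (1R,4R)-4-bromo-3,3-dimethyl-1-{[(1S,4R,5S,6S,9S)-6-methyl-10-oxo-9-(triethylsilyloxy)-11-oxatricyclo[4.3.2.0^1,5]undecan-4-yl]methyl}cyclohexyl acetate | CC(=O)O[C@@]1(C[C@H]2CC[C@@]34C(=O)O[C@@](C)(CC[C@@H]3O[Si](CC)(CC)CC)[C@@H]24)CC[C@@H](Br)C(C)(C)C1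
F9 | step 15 | (1R,4R)-4-bromo-1-{[(1S,4R,5S,6S,9S)-9-hydroxy-6-methyl-10-oxo-11-oxatricyclo[4.3.2.0^1,5]undecan-4-yl]methyl}-3,3-dimethylcyclohexyl acetate | CC(=O)O[C@@]1(C[C@H]2CC[C@@]34C(=O)O[C@@](C)(CC[C@@H]3O)[C@@H]24)CC[C@@H](Br)C(C)(C)C1
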